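**Plan**

- Cuts: (a) the bond from the benzylic CH2 of the side chain to C1 of the 4-hydroxyphenyl ring; (b) the ring bond O1–C6 of the oxane, opened to a δ-oxygenated ketone at C6; (c) the two side-chain CH2 carbons, traced back to a cyclopropanol built on an ester carbonyl (the future C6); (d) C2–C3, an aldol of the aryl aldehyde.
- Enabling feature: the O-bearing ring carbon C6 is separated from C1 of the 4-hydroxyphenyl ring by exactly two CH2 groups. At the ketone level C6 is therefore a β-aryl ketone, the product of an aryl halide and a ketone homoenolate stored in a cyclopropane (C6 plus the two CH2). C6 is also 1,5 to the O-bearing C2, so the ketone closes back to the O1/C2–C6 ring.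
- Forward: protected 5-hydroxyvanillin, then a vinylogous aldol (adds C3–C6), anti reduction, bis-silylation, Kulinkovich cyclopropanation, Pd ring-opening arylation (joins the arene, unveils the C6 ketone), reductive etherification (the only ring closure, made last), and deprotection.
- Stereochemistry: C2 from the Ti/BINOL-catalysed aldol (catalyst control); C4 from the hydroxyl-directed 1,3-anti reduction (controlled by C2); C6 from axial hydride delivery to the cyclic oxocarbenium ion (controlled by C2 and C4).

Key step: step 6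

Assumption: the Ti(IV)/(S)-BINOL catalyst is taken to deliver the (S)-carbinol from aromatic aldehydes in this vinylogous aldol; were the sense opposite, (R)-BINOL would be used and nothing else changes.

**Route**

Step 1
Reactants: 1 3,4-dihydroxy-5-methoxybenzaldehyde (5-hydroxyvanillin)
Product: 2 3,4-bis(benzyloxy)-5-methoxybenzaldehyde
Conditions: BnBr (2.3 equiv), K2CO3 (3 equiv), DMF, 60 °C
Reagents that add atoms: benzyl bromide, BrCc1ccccc1
Why: Williamson etherification, in which both phenoxides are benzylated while the aldehyde is inert; no stereocenter is involved.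

Step 2
Reactants: 2 3,4-bis(benzyloxy)-5-methoxybenzaldehyde; 3 1-methoxy-1,3-bis(trimethylsilyloxy)buta-1,3-diene
Product: 5 methyl (5S)-5-[3,4-bis(benzyloxy)-5-methoxyphenyl]-5-hydroxy-3-oxopentanoate, via bis-trimethylsilyl aldol adduct 4 (not isolated)
Conditions: Ti(OiPr)4 (10 mol %), (S)-BINOL (10 mol %), 4 Å MS, THF, −78 °C → rt; then TFA (cat.), THF/H2O, 0 °C
Reagents that add atoms: none
Why: Catalytic asymmetric vinylogous Mukaiyama aldol, in which the terminal CH2 of the bis-silyl dienolate adds to the Ti(IV)–BINOL-bound aldehyde, the ligand shielding one carbonyl face and so setting the (5S) carbinol under catalyst control; brief aqueous acid then removes both trimethylsilyl groups of 4 to unveil the β-keto ester.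

Step 3
Reactants: 5 methyl (5S)-5-[3,4-bis(benzyloxy)-5-methoxyphenyl]-5-hydroxy-3-oxopentanoate
Product: 6 methyl (3S,5S)-5-[3,4-bis(benzyloxy)-5-methoxyphenyl]-3,5-dihydroxypentanoate
Conditions: Me4NBH(OAc)3 (5 equiv), MeCN/AcOH (1:1), −30 °C
Reagents that add atoms: none
Why: Evans–Saksena 1,3-anti reduction, in which the C5 hydroxyl exchanges onto boron and delivers hydride intramolecularly through a chair-like six-membered transition state to the C3 ketone, which should set (3S) anti to C5; the ester is not reduced by the acetoxyborohydride.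

Step 4
Reactants: 6 methyl (3S,5S)-5-[3,4-bis(benzyloxy)-5-methoxyphenyl]-3,5-dihydroxypentanoate
Product: 7 methyl (3S,5S)-5-[3,4-bis(benzyloxy)-5-methoxyphenyl]-3,5-bis(triethylsilyloxy)pentanoate
Conditions: TESCl (2.5 equiv), imidazole (5 equiv), DMAP (cat.), DMF, 0 °C → rt
Reagents that add atoms: chlorotriethylsilane, CC[Si](Cl)(CC)CC
Why: Standard silylation of both secondary alcohols; the triethylsilyl ethers keep them out of the Grignard and palladium alkoxide chemistry of steps 5 and 6, and the benzylic one later serves as the oxygen nucleophile of the reductive etherification.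

Step 5
Reactants: 7 methyl (3S,5S)-5-[3,4-bis(benzyloxy)-5-methoxyphenyl]-3,5-bis(triethylsilyloxy)pentanoate
Product: 8 1-[(2S,4S)-4-[3,4-bis(benzyloxy)-5-methoxyphenyl]-2,4-bis(triethylsilyloxy)butyl]cyclopropan-1-ol
Conditions: EtMgBr (3.2 equiv, slow addition), Ti(OiPr)4 (0.3 equiv), THF, 0 °C → rt; aq. NH4Cl
Reagents that add atoms: ethylmagnesium bromide, CC[Mg]Br
Why: Kulinkovich cyclopropanation, in which EtMgBr and Ti(OiPr)4 form a titanacyclopropane that adds twice as a 1,2-dicarbanion to the ester carbonyl, turning it into the carbinol carbon of a 1-substituted cyclopropanol that carries the two future side-chain CH2 groups; silyl and benzyl ethers are inert and no stereocenter is touched.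

Step 6
Reactants: 8 1-[(2S,4S)-4-[3,4-bis(benzyloxy)-5-methoxyphenyl]-2,4-bis(triethylsilyloxy)butyl]cyclopropan-1-ol; 9 1-(benzyloxy)-4-bromobenzene
Product: 10 (5S,7S)-1-[4-(benzyloxy)phenyl]-7-[3,4-bis(benzyloxy)-5-methoxyphenyl]-5,7-bis(triethylsilyloxy)heptan-3-one
Conditions: Pd(OAc)2 (5 mol %), XPhos (10 mol %), Cs2CO3 (1.5 equiv), toluene (degassed), 80 °C
Reagents that add atoms: none
Why: Pd(0) inserts into the C–Br bond of 9, the cyclopropanol O–H exchanges onto Pd(II) under Cs2CO3, and strain-driven β-carbon elimination opens the three-membered ring to a palladium ketone homoenolate, whose C(sp3)–C(sp2) reductive elimination forms the benzylic CH2–aryl bond and at the same time unveils the C3 ketone, the future C6 of the oxane. The closest known reaction type is the palladium-catalysed ring-opening cross-coupling of 1-alkylcyclopropanols with aryl bromides to give β-aryl ketones. No ring is closed (the temporary cyclopropane is opened and thereby removed) and no stereocenter is created; the two silyloxy-bearing centers are not involved and should remain untouched. The selectivity needed is reductive elimination over β-hydride elimination of the homoenolate to a vinyl ketone, which the bulky biarylphosphine should secure, while regiochemistry of ring opening is no issue because the two cyclopropane CH2 groups are equivalent. Chemoselectivity rests on the substrate: the cyclopropanol is its only free hydroxyl, both secondary alcohols being silyl ethers that cannot form palladium alkoxides and be oxidised, and the weak heterogeneous base in toluene is chosen so that the β-silyloxy ketone product does not eliminate.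

Step 7
Reactants: 10 (5S,7S)-1-[4-(benzyloxy)phenyl]-7-[3,4-bis(benzyloxy)-5-methoxyphenyl]-5,7-bis(triethylsilyloxy)heptan-3-one
Product: 11 triethyl{[(2S,4R,6S)-2-[3,4-bis(benzyloxy)-5-methoxyphenyl]-6-{2-[4-(benzyloxy)phenyl]ethyl}oxan-4-yl]oxy}silane
Conditions: Et3SiH (3 equiv), TMSOTf (0.3 equiv), CH2Cl2, −78 °C
Reagents that add atoms: none
Why: Reductive etherification of a δ-silyloxy ketone, in which TMSOTf activates the ketone, the benzylic silyl ether oxygen closes the six-membered ring (6-exo attack on the carbonyl) and ionisation gives the cyclic oxocarbenium ion, to which Et3SiH adds along the axial trajectory of the half-chair that holds the C2 aryl and C4 silyloxy groups pseudo-equatorial, so the new C6 stereocenter should be (6S) with the side chain cis to both (substrate control).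

Step 8
Reactants: 11 triethyl{[(2S,4R,6S)-2-[3,4-bis(benzyloxy)-5-methoxyphenyl]-6-{2-[4-(benzyloxy)phenyl]ethyl}oxan-4-yl]oxy}silane
Product: 12 (2S,4R,6S)-2-[3,4-bis(benzyloxy)-5-methoxyphenyl]-6-{2-[4-(benzyloxy)phenyl]ethyl}oxan-4-ol
Conditions: PPTS (0.2 equiv), MeOH/CH2Cl2, rt
Reagents that add atoms: none
Why: Mild acid-catalysed methanolysis of the secondary triethylsilyl ether, PPTS being too weak to ionise the benzylic ring C–O bond or to touch the benzyl ethers; no stereocenter is affected.

Step 9
Reactants: 12 (2S,4R,6S)-2-[3,4-bis(benzyloxy)-5-methoxyphenyl]-6-{2-[4-(benzyloxy)phenyl]ethyl}oxan-4-ol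
Product: 13 5-[(2S,4R,6S)-4-hydroxy-6-[2-(4-hydroxyphenyl)ethyl]oxan-2-yl]-3-methoxybenzene-1,2-diol (target)
Conditions: H2 (1 atm), 10% Pd/C, EtOAc/MeOH, rt
Reagents that add atoms: none
Why: Catalytic hydrogenolysis, in which the three aryl benzyl ethers are cleaved over Pd/C under neutral conditions where the secondary benzylic C2–O bond of the oxane should react much more slowly, so the reaction is stopped once three equivalents of hydrogen are taken up; the catechol product is handled under inert gas.

**Compound list**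

1 | 3,4-dihydroxy-5-methoxybenzaldehyde (5-hydroxyvanillin) | COc1cc(C=O)cc(O)c1O | starting material
2 | 3,4-bis(benzyloxy)-5-methoxybenzaldehyde | COc1cc(C=O)cc(OCc2ccccc2)c1OCc1ccccc1 | intermediate
3 | 1-methoxy-1,3-bis(trimethylsilyloxy)buta-1,3-diene | COC(O[Si](C)(C)C)=CC(=C)O[Si](C)(C)C | starting material
4 | methyl (5S)-5-[3,4-bis(benzyloxy)-5-methoxyphenyl]-3,5-bis(trimethylsilyloxy)pent-2-enoate (not isolated) | COc1cc([C@@H](O[Si](C)(C)C)CC(O[Si](C)(C)C)=CC(=O)OC)cc(OCc2ccccc2)c1OCc1ccccc1 | intermediate
5 | methyl (5S)-5-[3,4-bis(benzyloxy)-5-methoxyphenyl]-5-hydroxy-3-oxopentanoate | COc1cc([C@@H](O)CC(=O)CC(=O)OC)cc(OCc2ccccc2)c1OCc1ccccc1 | intermediate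
6 | methyl (3S,5S)-5-[3,4-bis(benzyloxy)-5-methoxyphenyl]-3,5-dihydroxypentanoate | COc1cc([C@@H](O)C[C@H](O)CC(=O)OC)cc(OCc2ccccc2)c1OCc1ccccc1 | intermediate
7 | methyl (3S,5S)-5-[3,4-bis(benzyloxy)-5-methoxyphenyl]-3,5-bis(triethylsilyloxy)pentanoate | COc1cc([C@@H](O[Si](CC)(CC)CC)C[C@H](O[Si](CC)(CC)CC)CC(=O)OC)cc(OCc2ccccc2)c1OCc1ccccc1 | intermediate
8 | 1-[(2S,4S)-4-[3,4-bis(benzyloxy)-5-methoxyphenyl]-2,4-bis(triethylsilyloxy)butyl]cyclopropan-1-ol | COc1cc([C@@H](O[Si](CC)(CC)CC)C[C@H](O[Si](CC)(CC)CC)CC2(O)CC2)cc(OCc2ccccc2)c1OCc1ccccc1 | intermediate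
9 | 1-(benzyloxy)-4-bromobenzene | Brc1ccc(OCc2ccccc2)cc1 | starting material
10 | (5S,7S)-1-[4-(benzyloxy)phenyl]-7-[3,4-bis(benzyloxy)-5-methoxyphenyl]-5,7-bis(triethylsilyloxy)heptan-3-one | COc1cc([C@@H](O[Si](CC)(CC)CC)C[C@H](O[Si](CC)(CC)CC)CC(=O)CCc2ccc(OCc3ccccc3)cc2)cc(OCc2ccccc2)c1OCc1ccccc1 | intermediate
11 | triethyl{[(2S,4R,6S)-2-[3,4-bis(benzyloxy)-5-methoxyphenyl]-6-{2-[4-(benzyloxy)phenyl]ethyl}oxan-4-yl]oxy}silane | COc1cc([C@@H]2C[C@H](O[Si](CC)(CC)CC)C[C@H](CCc3ccc(OCc4ccccc4)cc3)O2)cc(OCc2ccccc2)c1OCc1ccccc1 | intermediate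
12 | (2S,4R,6S)-2-[3,4-bis(benzyloxy)-5-methoxyphenyl]-6-{2-[4-(benzyloxy)phenyl]ethyl}oxan-4-ol | COc1cc([C@@H]2C[C@H](O)C[C@H](CCc3ccc(OCc4ccccc4)cc3)O2)cc(OCc2ccccc2)c1OCc1ccccc1 | intermediate
13 | 5-[(2S,4R,6S)-4-hydroxy-6-[2-(4-hydroxyphenyl)ethyl]oxan-2-yl]-3-methoxybenzene-1,2-diol | COc1cc([C@@H]2C[C@H](O)C[C@H](CCc3ccc(O)cc3)O2)cc(O)c1O | target

**Step count and risks**

Total step count: 9. Longest linear sequence: 9 steps (1 to 13; 3 and 9 are purchased and enter in steps 2 and 6).

Steps most likely to fail:

1. Step 6. β-Hydride elimination of the palladium homoenolate to a vinyl ketone may outrun reductive elimination, and the base may cause β-elimination of the C5 silyloxy group in the product ketone. The fallback forms the same bond by a Heck arylation of an allylic alcohol instead of a homoenolate coupling. It sets out from 7: DIBAL-H (CH2Cl2, −78 °C) should stop at the aldehyde (3S,5S)-5-[3,4-bis(benzyloxy)-5-methoxyphenyl]-3,5-bis(triethylsilyloxy)pentanal F1. Vinylmagnesium bromide (THF, −78 °C) should then give the allylic alcohol (5R,7S)-7-[3,4-bis(benzyloxy)-5-methoxyphenyl]-5,7-bis(triethylsilyloxy)hept-1-en-3-ol F2 as both C3 epimers, which is of no consequence. Heck reaction of F2 with commercial 1-(benzyloxy)-4-iodobenzene under ligand-free phase-transfer conditions (Pd(OAc)2, Bu4NCl, NaHCO3, DMF, 50 °C) should place the aryl group on the terminal alkene carbon; β-hydride elimination toward the carbinol C–H and tautomerisation of the enol then give the saturated ketone from either epimer. The fallback comes back to the route at 10.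

2. Step 7. The Lewis acid may ionise the electron-rich benzylic C–O bond, leading to ring opening with over-reduction or elimination, and hydride delivery to the oxocarbenium ion may be incompletely face-selective. The fallback closes the ring at the other C–O bond and uses the benzylic cation deliberately. It sets out from 10: AcOH/THF/H2O (rt) should remove both silyl groups to give (5S,7S)-1-[4-(benzyloxy)phenyl]-7-[3,4-bis(benzyloxy)-5-methoxyphenyl]-5,7-dihydroxyheptan-3-one F3, which is in equilibrium with its cyclic hemiketal. Evans–Saksena reduction (Me4NBH(OAc)3, MeCN/AcOH, −30 °C), directed by the C5 hydroxyl, should give the 3,5-anti triol (3S,5R,7S)-1-[4-(benzyloxy)phenyl]-7-[3,4-bis(benzyloxy)-5-methoxyphenyl]heptane-3,5,7-triol F4. Catalytic TsOH·H2O (CH2Cl2, rt) should then effect dehydrative cyclisation: the C3 hydroxyl captures the benzylic cation reversibly, so thermodynamic control should give the all-equatorial 2,4,6-cis oxane, whose absolute configuration is fixed by the two untouched carbinol centers. The fallback comes back to the route at 12.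

3. Step 2. The electron-rich, hindered aldehyde may react sluggishly, and the catalyst may give insufficient enantioselectivity. The fallback replaces catalyst control by auxiliary control with separable diastereomers. It sets out from 2: acetate aldol with the chelated titanium enolate of (4R)-3-acetyl-4-isopropyl-1,3-thiazolidine-2-thione (TiCl4, iPr2NEt, CH2Cl2, −78 °C), which is expected to deliver the (S)-carbinol, should give (3S)-3-[3,4-bis(benzyloxy)-5-methoxyphenyl]-3-hydroxy-1-[(4R)-4-isopropyl-2-thioxo-1,3-thiazolidin-3-yl]propan-1-one F5, purified from its minor diastereomer by chromatography. Treatment with potassium methyl malonate, MgCl2 and imidazole (THF, rt) should transfer the acyl group from the auxiliary to the magnesium malonate, giving (5S)-5-[3,4-bis(benzyloxy)-5-methoxyphenyl]-5-hydroxy-2-(methoxycarbonyl)-3-oxopentanoic acid F6, not isolated, which decarboxylates on acidic work-up. The fallback comes back to the route at 5.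

**Further compounds**

F1 | step 6 | (3S,5S)-5-[3,4-bis(benzyloxy)-5-methoxyphenyl]-3,5-bis(triethylsilyloxy)pentanal | COc1cc([C@@H](O[Si](CC)(CC)CC)C[C@H](O[Si](CC)(CC)CC)CC=O)cc(OCc2ccccc2)c1OCc1ccccc1
F2 | step 6 | (5R,7S)-7-[3,4-bis(benzyloxy)-5-methoxyphenyl]-5,7-bis(triethylsilyloxy)hept-1-en-3-ol (both C3 epimers) | COc1cc([C@@H](O[Si](CC)(CC)CC)C[C@H](O[Si](CC)(CC)CC)CC(O)C=C)cc(OCc2ccccc2)c1OCc1ccccc1
F3 | step 7 | (5S,7S)-1-[4-(benzyloxy)phenyl]-7-[3,4-bis(benzyloxy)-5-methoxyphenyl]-5,7-dihydroxyheptan-3-one | COc1cc([C@@H](O)C[C@H](O)CC(=O)CCc2ccc(OCc3ccccc3)cc2)cc(OCc2ccccc2)c1OCc1ccccc1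
F4 | step 7 | (3S,5R,7S)-1-[4-(benzyloxy)phenyl]-7-[3,4-bis(benzyloxy)-5-methoxyphenyl]heptane-3,5,7-triol | COc1cc([C@@H](O)C[C@H](O)C[C@H](CCc2ccc(OCc3ccccc3)cc2)O)cc(OCc2ccccc2)c1OCc1ccccc1
F5 | step 2 | (3S)-3-[3,4-bis(benzyloxy)-5-methoxyphenyl]-3-hydroxy-1-[(4R)-4-isopropyl-2-thioxo-1,3-thiazolidin-3-yl]propan-1-one | COc1cc([C@@H](O)CC(=O)N2C(=S)SC[C@H]2C(C)C)cc(OCc2ccccc2)c1OCc1ccccc1
F6 | step 2 | (5S)-5-[3,4-bis(benzyloxy)-5-methoxyphenyl]-5-hydroxy-2-(methoxycarbonyl)-3-oxopentanoic acid | COc1cc([C@@H](O)CC(=O)C(C(=O)O)C(=O)OC)cc(OCc2ccccc2)c1OCc1ccccc1
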